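At 40 min I have to read this flask, and so far I have its earlier readings.

- delta: substrate 10 mM; partner 1 equiv; scavenger 1.5 equiv; the very flask that is asked about, followed so far
- flask: substrate 10 mM; partner 1.00 equiv; scavenger 1.50 equiv; time 40 min

delta run (percent of the substrate charged)

| time / min | substrate / % | target / % |
|---|---|---|
| 1.00 | 81 | 1 |
| 2.00 | 71 | 1 |
| 3.00 | 61 | 5 |
| 6.00 | 44 | 16 |
| 12.0 | 30 | 26 |

(scatter of a reading: 1.5 percentage points)

- part of the substrate that has reacted at 40 min
- share of the unused partner that is free and not bound as idle adduct, at 40 min

- released group is meant together with its idle adduct
- the analysis behind the earlier runs scatters by 1.5 percentage points, standard deviation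
- steps under discussion: substrate + partner -> intermediate + released group; intermediate -> target; partner + released group <-> idle adduct; scavenger + released group -> scavenged by-product; intermediate -> side product
- the earlier runs do not show how much of partner is bound; that part of a forecast is a guess

Substrate and partner enter the first step at equal charges, so while partner stays free the two stay equal. The rate is then k·s·s, with s the fraction of substrate left and k a constant. That integrates in closed form to s = τ/(τ+t), with t the time and τ the inverse of k, so each row gives τ = t·s/c, where c is the part reacted.

The row at 3.00 min gives 4.69 min, the row at 6.00 min gives 4.71 min, and the row at 12.0 min gives 5.14 min. I call τ the halving time, the time in which substrate falls to half of its charge while substrate and partner stay equal.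

These values rise a little from row to row, but with a scatter of 1.5 percentage points on each reading I claim no bound partner from them, and I take partner as free, which is a guess. I carry the last row, the one furthest along, and c = t/(t+τ) gives 88.6 %.

The forecast says 86 % reacted and 80 % free, the second being, in its words, “largely a guess”.

The flask gives 89.1 % reacted, with >99.9 % of the unused partner free.

    substrate + partner → intermediate + released group (k = 0.340 M⁻¹ s⁻¹)
    intermediate → target (k = 0.00170 s⁻¹)
    partner + released group ⇌ idle adduct, settled at all times (K = 200 M⁻¹)
    scavenger + released group → scavenged by-product (k = 43.0 M⁻¹ s⁻¹)
    intermediate → side product (k = 0.00160 s⁻¹)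

At 40.0 min this flask holds substrate at 10.9 % and partner at 10.9 %, with idle adduct at 3.40 × 10⁻⁴ mM. The same τ puts substrate at 20.4 % at 20.0 min, and the flask holds 19.7 %. A neighbour flask is charged with 17 mM of substrate, with equivalents and time held. I scale τ in inverse proportion to the charge, to 3.03 min, so I reckon c at 93.0 %. That neighbour flask gives 93.3 %.

Readings and results are simulated from invented constants, noise included.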